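- Start from an invariant: take it that each product molecule costs one partner, so that in this flask product made plus partner unspent, in whatever form it waits, stays equal to the charge.

all flasks: left-handed substrate 0.40 M; right-handed substrate 0.40 M; added ligand 19 mM

| charge | partner | free catalyst | remark | time |
|---|---|---|---|---|
| north-west | 0.60 equiv | 1.2 mol% | the very flask that is asked about, followed so far |  |
| north | 0.60 equiv | 1.8 mol% | run made earlier |  |
| flask | 0.600 equiv | 1.2 mol% |  | 6.0 d |

| run | time / d | left-handed product / % | right-handed product / % |
|---|---|---|---|
| north-west | 0.250 | 2.3 | 0.6 |
| north-west | 0.500 | 3.9 | 2.6 |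
| north-west | 1.25 | 6.3 | 4.4 |
| north-west | 3.00 | 9.6 | 9.2 |
| north | 0.208 | 3.9 | 1.7 |
| north | 0.417 | 5.9 | 3.2 |
| north | 1.04 | 7.9 | 5.9 |
| north | 2.50 | 11.7 | 10.9 |

(scatter of a reading: 0.5 percentage points)

- free catalyst is single-handed; left-handed substrate and right-handed substrate are mirror images of each other, charged as a racemate, each of them at the stated concentration
- an excess is the difference of the two amounts in percent of their sum
- an excess is below zero if the other one leads

- excess of left-handed product over right-handed product in the product at 8.0 h
- excess of left-handed product over right-handed product in the product at 6.0 d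
- part of the left-handed substrate and right-handed substrate charged together that has reacted at 6.0 d

- Turn the question round and ask what the substrates would need in order to run out first: [partner] would have to reach [left-handed substrate] + [right-handed substrate], yet this flask starts at 0.240 M against 0.800 M, so partner is the limiting reagent and the reacted part has a ceiling of 30.0%.
- Reckon with the room left, one minus the product total over that ceiling, which in the north-west run reads 64.3% at 1.25 d and 37.3% at 3.00 d.
- Call the logarithmic fall of that room per day the room constant, 0.311 d⁻¹, a half-time of 2.23 d; the north run, at 1.8 mol%, reads 0.537 d⁻¹, so take the constant as roughly proportional to loading.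
- Carry the room on from 3.00 d to 6.0 d: the reckoning gives 14.7%, so commit to 25.6% reacted.
- The forecast gave 33%, −4.5% and 29%, the last above my figure, allowing “some slowing from substrate and partner depletion”.
- The flask gives 37.6%, 1.30% and 25.0% reacted, and at 6.0 d its unbound partner stands at 9.3% of charge, less than the 65% of left-handed substrate. Its room, taken from the reacted part, is 16.8%, above the reckoned 14.7%.

    free catalyst + left-handed substrate ⇌ catalyst intermediate A (K = 1.00 M⁻¹, k = 498 M⁻¹ h⁻¹)
    free catalyst + right-handed substrate ⇌ catalyst intermediate B (K = 1.27 M⁻¹, k = 47.0 M⁻¹ h⁻¹)
    partner + catalyst intermediate A → free catalyst + left-handed product (k = 242 M⁻¹ h⁻¹)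
    partner + catalyst intermediate B → free catalyst + right-handed product (k = 81.3 M⁻¹ h⁻¹)
    left-handed product ⇌ right-handed product (k = 0.0325 h⁻¹)
    partner ⇌ dormant form (K = 0.700, k = 0.0598 h⁻¹)
    free catalyst + added ligand ⇌ idle complex, settled at all times (K = 1480 M⁻¹)

- On the neighbour flask with 0.48 mol% of free catalyst and the same ceiling, scale the room constant by loading and run it from the start: the reckoning gives a room of 47.4% at 6.0 d, so 15.8% reacted, and that flask gives 14.9%.

The data stem from a simulated flask with constants of no real substance.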